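**Strategy.** Gmelinol is numbered as 3,7-dioxabicyclo[3.3.0]octane: ring A is C1(OH)–C2(Ar)–O3–C4H2–C5, ring B is C1–C5–C6(Ar)–O7–C8H2. Ring A is assembled in one operation from veratraldehyde (C2, O3) and a C1–C5–C4 unit. The precursor is a malic-acid-derived 2-tert-butyl-1,3-dioxolan-4-one that carries a 1-aroylvinyl group; its dienolate attacks the aldehyde through C1 (bond C1–C2) and the aldolate closes onto C4 (bond O3–C4). The step exploits C1 as the α-carbon of a masked α-hydroxy acid (C8 as carboxyl) and C4 as the β-carbon of an enone whose carbonyl is C6. The acetal carbon relays chirality. Ring B is closed last by hemiketal reduction, which sets the endo aryl group.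

Key step: step 4

Remark: "target C-n" below refers to the bicyclic numbering above. The ketone α-carbon created in step 4 (target C5) is expected as a mixture of epimers and is carried as such until step 6, where it converges. Compounds 1, 2, 4 and 8 are commercial.

Step 1
Reactants: 1 (S)-malic acid; 2 pivalaldehyde
Product: 3 2-[(2S,4S)-2-tert-butyl-5-oxo-1,3-dioxolan-4-yl]acetic acid (cis)
Conditions: TsOH·H2O (cat.), H2SO4 (cat.), pentane, reflux, azeotropic removal of water; recrystallisation
Reagents that add atoms: none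
Why: Acid-catalysed acetalisation of the α-hydroxy acid unit should give the five-membered dioxolanone, whose new acetal centre forms cis to the side chain under thermodynamic control and stores the chirality for step 4 (self-regeneration of stereocentres).

Step 2
Reactants: 3 2-[(2S,4S)-2-tert-butyl-5-oxo-1,3-dioxolan-4-yl]acetic acid; 4 veratrole (1,2-dimethoxybenzene)
Product: 6 (2S,5S)-2-tert-butyl-5-[2-(3,4-dimethoxyphenyl)-2-oxoethyl]-1,3-dioxolan-4-one, via acid chloride 5 (not isolated)
Conditions: (COCl)2, DMF (cat.), CH2Cl2, 0 °C to rt; then 4, AlCl3, CH2Cl2, 0 °C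
Reagents that add atoms: none
Why: The acid chloride should acylate veratrole para to a methoxy group (Friedel–Crafts acylation), which brings in the ring B aryl group and target C6 as a ketone without touching the stereocentres.

Step 3
Reactants: 6 (2S,5S)-2-tert-butyl-5-[2-(3,4-dimethoxyphenyl)-2-oxoethyl]-1,3-dioxolan-4-one
Product: 7 (2S,5S)-2-tert-butyl-5-[3-(3,4-dimethoxyphenyl)-3-oxoprop-1-en-2-yl]-1,3-dioxolan-4-one
Conditions: (CH2O)n, PhNHMe·CF3CO2H, THF, reflux
Reagents that add atoms: formaldehyde (as paraformaldehyde), C=O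
Why: Mannich-type α-methylenation of the aryl ketone (aminomethylation of the enol, then loss of the amine) installs target C4 as the terminus of an aryl vinyl ketone; a shift of the double bond into conjugation with the lactone would be harmless, since both isomers give the same dienolate and the acetal carbon keeps the stereochemical information.

Step 4
Reactants: 7 (2S,5S)-2-tert-butyl-5-[3-(3,4-dimethoxyphenyl)-3-oxoprop-1-en-2-yl]-1,3-dioxolan-4-one; 8 veratraldehyde (3,4-dimethoxybenzaldehyde)
Product: 12 (2S,5R,6R)-2-tert-butyl-9-(3,4-dimethoxybenzoyl)-6-(3,4-dimethoxyphenyl)-1,3,7-trioxaspiro[4.4]nonan-4-one (both C9 epimers), via lithium dienolate 9 (not isolated), via lithium aldolate 10 (not isolated), via lithium enolate 11 (not isolated)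
Conditions: 7 added to LiN(SiMe3)2, THF, −78 °C; then 8, −78 to −30 °C; AcOH, −78 °C
Reagents that add atoms: none
Why: Proposed new method: LiN(SiMe3)2 removes the C5–H of 7 (α to the lactone carbonyl and allylic) to give the cross-conjugated dienolate 9, which adds through its α-carbon to 8 to form bond C1–C2 (aldolate 10); the alkoxide then adds to the CH2 terminus of the neighbouring aryl vinyl ketone to form bond O3–C4, and the ketone enolate 11 is protonated on quench, the reasoning being that this closure is the microscopic reverse of the familiar base-induced β-elimination of 3-acyl tetrahydrofurans and is driven by formation of the more stable enolate. The closest known reaction types are the aldol addition of lithium enolates of 2-tert-butyl-1,3-dioxolan-4-ones to aldehydes and the 5-endo-trig oxa-Michael cyclisation of γ-hydroxy vinyl sulfones. Ring A is closed in the 5-endo-trig mode. The spiro carbon (target C1) is controlled by the acetal carbon, the aldehyde entering anti to the tert-butyl group with net retention of the malic acid configuration; the carbinol carbon (target C2) is controlled by a closed, lithium-bridged chair transition state with the aryl group equatorial, which places the aryl group cis to the ring oxygen on the spiro carbon; the ketone α-carbon (target C5) is not controlled here and converges in step 6. The step needs α- over γ-attack of the dienolate, which the chelated transition state of the ester-type enolate should secure, and ring closure over β-elimination of the acetal oxygen from 11, which the low temperature and the cold acidic quench should secure.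

Step 5
Reactants: 12 (2S,5R,6R)-2-tert-butyl-9-(3,4-dimethoxybenzoyl)-6-(3,4-dimethoxyphenyl)-1,3,7-trioxaspiro[4.4]nonan-4-one
Product: 13 (2R,3S)-2-(3,4-dimethoxyphenyl)-4-[(3,4-dimethoxyphenyl)(hydroxy)methyl]-3-(hydroxymethyl)oxolan-3-ol (epimers at C4; epimers at the side-chain carbinol carbon)
Conditions: LiAlH4, THF, 0 °C
Reagents that add atoms: none
Why: Hydride reduction should convert the aryl ketone into the carbinol (epimers, reoxidised in step 6) and the acylal-type dioxolanone carbonyl into the primary alcohol (target C8), which frees the tertiary hydroxyl and releases the auxiliary as 2,2-dimethylpropan-1-ol.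

Step 6
Reactants: 13 (2R,3S)-2-(3,4-dimethoxyphenyl)-4-[(3,4-dimethoxyphenyl)(hydroxy)methyl]-3-(hydroxymethyl)oxolan-3-ol
Product: 15 (1S,2R,5S)-2,6-bis(3,4-dimethoxyphenyl)-3,7-dioxabicyclo[3.3.0]octane-1,6-diol (hemiketal; either configuration at C6), via keto-diol 14 (not isolated)
Conditions: MnO2, CH2Cl2, rt; then Et3N (cat.), rt
Reagents that add atoms: none
Why: MnO2 oxidation should be selective for the benzylic secondary alcohol; keto-diol 14 closes to the five-membered hemiketal (5-exo-trig) only when the aroyl group is cis to the CH2OH group on ring A, and base-mediated epimerisation α to the ketone should feed the other epimer into this sink, which sets target C5 (cis ring fusion).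

Step 7
Reactants: 15 (1S,2R,5S)-2,6-bis(3,4-dimethoxyphenyl)-3,7-dioxabicyclo[3.3.0]octane-1,6-diol
Product: 16 (+)-gmelinol, (1S,2R,5R,6R)-2,6-bis(3,4-dimethoxyphenyl)-3,7-dioxabicyclo[3.3.0]octan-1-ol
Conditions: Et3SiH, BF3·OEt2, CH2Cl2, −78 °C
Reagents that add atoms: none
Why: Lewis-acid-mediated ionic hydrogenation of the cyclic hemiketal: ionisation at C6 of the cis-fused bicycle is followed by hydride delivery from Et3SiH to the convex face, so that the aryl group at C6 should end endo (6R).

**Compound list**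

1 | (S)-malic acid | O[C@@H](CC(=O)O)C(=O)O | starting material
2 | pivalaldehyde (2,2-dimethylpropanal) | CC(C)(C)C=O | starting material
3 | 2-[(2S,4S)-2-tert-butyl-5-oxo-1,3-dioxolan-4-yl]acetic acid (cis) | O=C1O[C@@H](C(C)(C)C)O[C@H]1CC(=O)O | intermediate
4 | veratrole (1,2-dimethoxybenzene) | COc1ccccc1OC | starting material
5 | 2-[(2S,4S)-2-tert-butyl-5-oxo-1,3-dioxolan-4-yl]acetyl chloride | O=C1O[C@@H](C(C)(C)C)O[C@H]1CC(=O)Cl | intermediate
6 | (2S,5S)-2-tert-butyl-5-[2-(3,4-dimethoxyphenyl)-2-oxoethyl]-1,3-dioxolan-4-one | O=C1O[C@@H](C(C)(C)C)O[C@H]1CC(=O)c2ccc(OC)c(OC)c2 | intermediate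
7 | (2S,5S)-2-tert-butyl-5-[3-(3,4-dimethoxyphenyl)-3-oxoprop-1-en-2-yl]-1,3-dioxolan-4-one | O=C1O[C@@H](C(C)(C)C)O[C@H]1C(=C)C(=O)c2ccc(OC)c(OC)c2 | intermediate
8 | veratraldehyde (3,4-dimethoxybenzaldehyde) | COc1ccc(C=O)cc1OC | starting material
9 | lithium (2S)-2-tert-butyl-5-[3-(3,4-dimethoxyphenyl)-3-oxoprop-1-en-2-yl]-1,3-dioxol-4-olate (dienolate of 7) | [Li+].[O-]C1=C(C(=C)C(=O)c2ccc(OC)c(OC)c2)O[C@H](C(C)(C)C)O1 | intermediate
10 | lithium (R)-[(2S,4R)-2-tert-butyl-4-[3-(3,4-dimethoxyphenyl)-3-oxoprop-1-en-2-yl]-5-oxo-1,3-dioxolan-4-yl](3,4-dimethoxyphenyl)methanolate (aldolate) | [Li+].COc1ccc([C@@H]([O-])[C@@]2(C(=C)C(=O)c3ccc(OC)c(OC)c3)O[C@H](C(C)(C)C)OC2=O)cc1OC | intermediate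
11 | lithium enolate of 12 (enolate of the aryl ketone, exocyclic to the oxolane ring) | [Li+].COc1ccc([C@H]2OCC(=C([O-])c3ccc(OC)c(OC)c3)[C@@]24O[C@H](C(C)(C)C)OC4=O)cc1OC | intermediate
12 | (2S,5R,6R)-2-tert-butyl-9-(3,4-dimethoxybenzoyl)-6-(3,4-dimethoxyphenyl)-1,3,7-trioxaspiro[4.4]nonan-4-one (both C9 epimers) | COc1ccc([C@H]2OCC(C(=O)c3ccc(OC)c(OC)c3)[C@@]24O[C@H](C(C)(C)C)OC4=O)cc1OC | intermediate
13 | (2R,3S)-2-(3,4-dimethoxyphenyl)-4-[(3,4-dimethoxyphenyl)(hydroxy)methyl]-3-(hydroxymethyl)oxolan-3-ol (epimers at C4 and at the carbinol carbon) | COc1ccc([C@H]2OCC(C(O)c3ccc(OC)c(OC)c3)[C@]2(O)CO)cc1OC | intermediate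
14 | (3,4-dimethoxyphenyl)[(3S,4S,5R)-5-(3,4-dimethoxyphenyl)-4-hydroxy-4-(hydroxymethyl)oxolan-3-yl]methanone (aroyl cis to CH2OH) | COc1ccc([C@H]2OC[C@H](C(=O)c3ccc(OC)c(OC)c3)[C@]2(O)CO)cc1OC | intermediate
15 | (1S,2R,5S)-2,6-bis(3,4-dimethoxyphenyl)-3,7-dioxabicyclo[3.3.0]octane-1,6-diol (cis-fused hemiketal, either configuration at C6) | COc1ccc([C@H]2OC[C@@H]3C(O)(c4ccc(OC)c(OC)c4)OC[C@]23O)cc1OC | intermediate
16 | (+)-gmelinol, (1S,2R,5R,6R)-2,6-bis(3,4-dimethoxyphenyl)-3,7-dioxabicyclo[3.3.0]octan-1-ol | COc1ccc([C@H]2OC[C@@H]3[C@H](c4ccc(OC)c(OC)c4)OC[C@]23O)cc1OC | target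

**Summary**

Total step count: 7. Longest linear sequence: 7 steps (from 1).

Steps most likely to fail:

Step 4 (labelled step). The dienolate may react through its γ-carbon, or ring closure may be slower than β-elimination of the acetal oxygen from enolate 11. The fallback uses known reactions only, sets out from 6 and returns at 12; it moves the ring closure to the aldehyde oxidation level at target C4. Condensation of 6 with N,N-dimethylformamide dimethyl acetal (neat, 90 °C) should give enaminone F1, whose side chain is no longer a Michael acceptor. Deprotonation (LiN(SiMe3)2, THF, −78 °C) and aldol addition to 8 under the same acetal control should give hydroxy enaminone F2. On acidification (AcOH, rt) the hydroxyl should add to the vinylogous iminium carbon in the 5-exo-trig mode, with loss of dimethylamine, to give 2,3-dihydrofuran F3 (a vinylogous ester). Hydrogenation of its ring double bond (H2, Pd/C, EtOAc) returns to 12.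

Step 3. The dioxolanone may fragment by β-elimination of the acetal oxygen, or the enone may oligomerise, under the hot ammonium-salt conditions. The fallback sets out from 6 and returns at 7 by a stepwise aminomethylation at low temperature. Soft enolisation (Me3SiOTf, Et3N, CH2Cl2, 0 °C) should give silyl enol ether F4. Reaction with dimethylmethylideneammonium iodide (CH2Cl2, rt) should give Mannich base F5. N-Methylation (MeI) and elimination of trimethylamine (NaHCO3, CH2Cl2/H2O, rt) then give 7.

Step 7. Facial selectivity may erode through reversible ionisation of the benzylic C6–O7 bond (drift to the exo aryl epimer), or the tertiary alcohol may ionise. The fallback sets out from 15 (through its open form 14) and returns at 16; the C6 configuration is set by a reagent and kept by an SN2 closure at C8. Oxazaborolidine-catalysed borane reduction of the aryl ketone (Corey–Bakshi–Shibata reduction, (S)-methyl oxazaborolidine, BH3·SMe2, aryl as the large group) should give (R)-carbinol F6. Selective sulfonylation of the primary hydroxyl (TsCl, Et3N, Bu2SnO cat., CH2Cl2) should give tosylate F7. Base (NaH, THF, 0 °C) then closes ring B by attack of the C6 alkoxide on C8 (5-exo-tet Williamson etherification, retention at C6) to give 16.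

**Further compounds**

F1 | step 4 | (2S,5S)-2-tert-butyl-5-[1-(dimethylamino)-3-(3,4-dimethoxyphenyl)-3-oxoprop-1-en-2-yl]-1,3-dioxolan-4-one | O=C1O[C@@H](C(C)(C)C)O[C@H]1C(=CN(C)C)C(=O)c2ccc(OC)c(OC)c2
F2 | step 4 | (2S,5R)-2-tert-butyl-5-[(R)-(3,4-dimethoxyphenyl)(hydroxy)methyl]-5-[1-(dimethylamino)-3-(3,4-dimethoxyphenyl)-3-oxoprop-1-en-2-yl]-1,3-dioxolan-4-one | COc1ccc([C@@H](O)[C@@]2(C(=CN(C)C)C(=O)c3ccc(OC)c(OC)c3)O[C@H](C(C)(C)C)OC2=O)cc1OC
F3 | step 4 | (2S,5R,6R)-2-tert-butyl-9-(3,4-dimethoxybenzoyl)-6-(3,4-dimethoxyphenyl)-1,3,7-trioxaspiro[4.4]non-8-en-4-one | COc1ccc([C@H]2OC=C(C(=O)c3ccc(OC)c(OC)c3)[C@@]24O[C@H](C(C)(C)C)OC4=O)cc1OC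
F4 | step 3 | (2S,5S)-2-tert-butyl-5-[2-(3,4-dimethoxyphenyl)-2-(trimethylsilyloxy)ethenyl]-1,3-dioxolan-4-one | O=C1O[C@@H](C(C)(C)C)O[C@H]1C=C(O[Si](C)(C)C)c2ccc(OC)c(OC)c2
F5 | step 3 | (2S,5S)-2-tert-butyl-5-[3-(dimethylamino)-1-(3,4-dimethoxyphenyl)-1-oxopropan-2-yl]-1,3-dioxolan-4-one (epimers at the side-chain carbon) | O=C1O[C@@H](C(C)(C)C)O[C@H]1C(CN(C)C)C(=O)c2ccc(OC)c(OC)c2
F6 | step 7 | (2R,3S,4R)-2-(3,4-dimethoxyphenyl)-4-[(R)-(3,4-dimethoxyphenyl)(hydroxy)methyl]-3-(hydroxymethyl)oxolan-3-ol | COc1ccc([C@H]2OC[C@H]([C@@H](O)c3ccc(OC)c(OC)c3)[C@]2(O)CO)cc1OC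
F7 | step 7 | [(2R,3S,4R)-2-(3,4-dimethoxyphenyl)-4-[(R)-(3,4-dimethoxyphenyl)(hydroxy)methyl]-3-hydroxyoxolan-3-yl]methyl 4-methylbenzenesulfonate | COc1ccc([C@H]2OC[C@H]([C@@H](O)c3ccc(OC)c(OC)c3)[C@]2(O)COS(=O)(=O)c4ccc(C)cc4)cc1OC
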